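Start from a one-step world: let partner react with left-handed substrate and nothing else, and take the dissolving of gas into partner as fast, so that c(partner) stays where the held gas of 37 mM keeps it. Each left-handed molecule then has a constant chance per second, the pseudo-first-order case, and the percent curve does not depend on the charge. The runs agree: at 90.0 s beta gives 42% and epsilon 44% left-handed product, though epsilon's charge is 1.48 times beta's. So read the flask off the same curve. In this world left-handed product tops out at half of the two substrates charged.

common to all: gas 37 mM (held)

| charge | left-handed substrate | right-handed substrate | remark | time |
|---|---|---|---|---|
| beta | 0.042 M | 0.042 M | run made earlier |  |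
| epsilon | 0.062 M | 0.062 M | run made earlier |  |
| flask | 0.083 M | 0.083 M |  | 2.0 min |

| run | time / s | left-handed product / % | right-handed product / % |
|---|---|---|---|
| beta | 10.0 | 12 | 0 |
| beta | 12.0 | 13 | 2 |
| beta | 20.0 | 19 | 2 |
| beta | 40.0 | 29 | 3 |
| beta | 60.0 | 35 | 4 |
| beta | 90.0 | 42 | 3 |
| epsilon | 10.0 | 8 | 0 |
| epsilon | 12.0 | 14 | 0 |
| epsilon | 20.0 | 19 | 2 |
| epsilon | 40.0 | 27 | 1 |
| epsilon | 60.0 | 33 | 2 |
| epsilon | 90.0 | 44 | 4 |

(standard deviation of a reading: 1.5 percentage points)

1. excess of left-handed product over right-handed product in the product at 6.0 s
2. excess of left-handed product over right-handed product in the product at 2.0 min
3. part of the left-handed substrate and right-handed substrate charged together that has reacted at 2.0 min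

- partner is single-handed; left-handed substrate and right-handed substrate are mirror images of each other, charged as a racemate, each of them at the stated concentration
- at the start none of partner is dissolved
- candidate steps: partner + left-handed substrate -> left-handed product; right-handed substrate <-> achiral form; left-handed substrate <-> achiral form; partner <-> dormant form; partner -> decomposed reagent; partner + right-handed substrate -> right-handed product; gas <-> partner
- what has gone into achiral form counts as reacted
- an excess is below zero if the other one leads
- the handed part of partner does not stay in what it makes, so the products of the two hands are mirror images too

Add the second step, partner with right-handed substrate. Both steps use the same c(partner), so it drops out of their ratio, and products form in the ratio s times c(left-handed substrate) over c(right-handed substrate). Here s, the hand ratio or selectivity factor, says how many times faster partner takes left-handed substrate than right-handed at equal concentration. Summing the first three times of both runs, left-handed product over right-handed product, gives s = 14.2. This is a rough reading, since the right-handed readings there are 2% or less against a scatter of 1.5 percentage points. Take the substrates as equal at 6.0 s: the excess is s less one over s plus one, and I reckon 86.8% for the flask. Later c(left-handed substrate) drops below c(right-handed substrate), so the ratio falls, and the excess with it.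

Now add the rest. Dormant form and decomposed reagent draw on partner, but with c(partner) held, my reckoning stands. Achiral form counts as reacted, so the reacted part lies above the product sum by c(achiral form); no reading shows that amount, so I give no figure.

The forecast gives an excess of 90% at 6.0 s (80% to 97%), and at 2.0 min an excess of 82% (72% to 89%) and 56% reacted (50% to 68%), with “a little achiral form”. Its early excess stands above my reckoning.

The flask gives an excess of 86.5% at 6.0 s, then an excess of 77.7% and 72.2% reacted at 2.0 min, the reacted part being 16 points above the forecast.

    partner + left-handed substrate → left-handed product (k = 0.733 L mol⁻¹ s⁻¹)
    right-handed substrate ⇌ achiral form (K = 0.980, k = 0.0198 s⁻¹)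
    left-handed substrate ⇌ achiral form (K = 0.980, k = 0.0198 s⁻¹)
    partner ⇌ dormant form (K = 9.83, k = 0.0369 s⁻¹)
    partner → decomposed reagent (k = 0.0385 s⁻¹)
    partner + right-handed substrate → right-handed product (k = 0.0498 L mol⁻¹ s⁻¹)
    gas ⇌ partner, rate k7*(csat - [partner]) (kL = 3.49 s⁻¹)

In the flask at 2.00 min, products make 56.4% of the two substrates charged and achiral form 15.8%. Use s once more at that moment: left-handed substrate 7.90% against right-handed substrate 19.9% gives a product-forming ratio of 5.64, so the product being made then has an excess of 69.8%, lower than the pooled 77.7%.

(The data come from a simulation with made-up constants; scatter was added.)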